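**Plan**

- Retrosynthesis: the three benzyl–oxygen bonds and the C4–H bond are cut first (target ← tribenzyl oxan-4-ol ← oxan-4-one). The oxan-4-one is then cut at O1–C2 (ring opening, retro-oxa-Michael) and at C5–C6 (retro-aldol).
- Enabling feature: in the oxane ring (O1, C2–C6) the C4 oxygen is β to O1 on both sides, and C2 is benzylic on the guaiacyl ring. At the C4 ketone level, O1–C2 is therefore the β-alkoxy bond of an (E)-aryl enone, and C5–C6 is the bond of a β-hydroxy ketone next to the oxygenated C1′.
- Forward: fragment 1 is a 2-silyloxy-1,3-diene from dehydrozingerone (2 steps); fragment 2 is an (S)-α-benzyloxy aldehyde from L-tyrosine (4 steps). They are joined at C5–C6, and the only ring formed (the oxane) closes at O1–C2 in the same flask. Ketone reduction and debenzylation follow.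
- Stereochemistry: C1′ comes from L-tyrosine (diazotisation with retention). C6 is set by Cram-chelate control from C1′. C2 is set by reversible ring closure to the 2,6-cis diequatorial chair. C4 is set by equatorial hydride delivery, which gives the axial alcohol.

Key step: step 7

Remark: oxane numbering is O1, C2 (guaiacyl-bearing), C3, C4 (carbinol), C5, C6, with side chain C1′ (carbinol) and C2′; the target is (2R,4S,6S,1′S), with the C2 aryl and C6 side chain cis and the C4 hydroxyl trans to both (axial).

**Route**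

Step 1
Reactants: 1 L-tyrosine
Product: 4 (S)-2-hydroxy-3-(4-hydroxyphenyl)propanoic acid, via diazonium carboxylate 2 (not isolated), via α-lactone 3 (not isolated)
Conditions: NaNO2, 1 M H2SO4 (aq), 0 °C to rt
Reagents that add atoms: water, O
Why: Diazotisation of the α-amino acid; the diazonium carboxylate loses N2 with participation of the neighbouring carboxylate (α-lactone, first inversion) and water opens the lactone at the α-carbon (second inversion), so the (S) configuration of L-tyrosine is retained at the future C1′.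

Step 2
Reactants: 4 (S)-2-hydroxy-3-(4-hydroxyphenyl)propanoic acid
Product: 5 benzyl (S)-3-[4-(benzyloxy)phenyl]-2-hydroxypropanoate
Conditions: BnBr (2.2 equiv), K2CO3, DMF, rt
Reagents that add atoms: benzyl bromide, BrCc1ccccc1
Why: Williamson-type O-alkylation; K2CO3 deprotonates only the carboxylic acid and the phenol, so SN2 reaction with benzyl bromide should give the benzyl ester and the aryl benzyl ether while the secondary hydroxyl stays free and the stereocenter is untouched.

Step 3
Reactants: 5 benzyl (S)-3-[4-(benzyloxy)phenyl]-2-hydroxypropanoate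
Product: 6 benzyl (S)-2-(benzyloxy)-3-[4-(benzyloxy)phenyl]propanoate
Conditions: BnOC(=NH)CCl3 (1.5 equiv), TfOH (cat.), CH2Cl2/cyclohexane, 0 °C to rt
Reagents that add atoms: benzyl 2,2,2-trichloroacetimidate, N=C(OCc1ccccc1)C(Cl)(Cl)Cl
Why: Acid-catalysed benzylation with the trichloroacetimidate needs no base, so the enolisable α-hydroxy ester should be etherified without racemisation; the benzyl ether is the chelating group needed in step 7.

Step 4
Reactants: 6 benzyl (S)-2-(benzyloxy)-3-[4-(benzyloxy)phenyl]propanoate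
Product: 7 (S)-2-(benzyloxy)-3-[4-(benzyloxy)phenyl]propanal
Conditions: i-Bu2AlH (1.1 equiv), CH2Cl2, −78 °C; then KNaC4H4O6 (aq)
Reagents that add atoms: none
Why: Partial ester reduction; at −78 °C the tetrahedral aluminium hemiacetal (stabilised by the α-alkoxy group) should persist until work-up, which releases the aldehyde, and the aldehyde is used at once to avoid epimerisation.

Step 5
Reactants: 8 dehydrozingerone
Product: 9 (E)-4-[4-(benzyloxy)-3-methoxyphenyl]but-3-en-2-one
Conditions: BnBr, K2CO3, acetone, reflux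
Reagents that add atoms: benzyl bromide, BrCc1ccccc1
Why: Williamson ether synthesis on the phenoxide; the enone is inert to these conditions and the E geometry is kept.

Step 6
Reactants: 9 (E)-4-[4-(benzyloxy)-3-methoxyphenyl]but-3-en-2-one
Product: 10 (E)-{[4-(4-(benzyloxy)-3-methoxyphenyl)buta-1,3-dien-2-yl]oxy}triethylsilane
Conditions: TESOTf, Et3N, CH2Cl2, 0 °C
Reagents that add atoms: triethylsilyl trifluoromethanesulfonate, CC[Si](CC)(CC)OS(=O)(=O)C(F)(F)F
Why: Soft enolisation of the methyl ketone, whose methyl group is the only enolisable position because the other α-carbon is vinylic, should give the 2-silyloxy-1,3-diene with the E styrene unit intact.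

Step 7
Reactants: 7 (S)-2-(benzyloxy)-3-[4-(benzyloxy)phenyl]propanal; 10 (E)-{[4-(4-(benzyloxy)-3-methoxyphenyl)buta-1,3-dien-2-yl]oxy}triethylsilane
Product: 12 (2R,6S)-2-[4-(benzyloxy)-3-methoxyphenyl]-6-{(1S)-1-(benzyloxy)-2-[4-(benzyloxy)phenyl]ethyl}oxan-4-one, via hydroxy enone 11 (not isolated)
Conditions: MgBr2·OEt2 (3 equiv), CH2Cl2, −78 to −20 °C; then CF3CO2H, 0 °C to rt
Reagents that add atoms: none
Why: MgBr2 locks aldehyde 7 in a five-membered chelate between the carbonyl oxygen and the C1′ benzyloxy oxygen, the terminal CH2 of enol silane 10 adds to it in a Mukaiyama aldol reaction that forms C5–C6 and gives, after loss of the silyl group, the (E)-β-hydroxy aryl enone 11, and CF3CO2H then activates the enone so that the new hydroxyl (O1) adds to its benzylic β-carbon (C2). The closest known reaction type is the Lewis-acid cyclocondensation of 2-silyloxy-1,3-dienes with aldehydes completed by CF3CO2H (the stepwise Mukaiyama aldol/oxa-Michael form of the hetero-Diels–Alder reaction), together with chelation-controlled Mukaiyama additions to α-benzyloxy aldehydes. The oxane ring closes in the 6-endo-trig mode by formation of the O1–C2 bond. C6 is set by the Cram chelate, which is attacked on the face anti to the arylmethyl substituent (C2′), giving the C6/C1′ syn relationship (6S from the 1′S aldehyde); C2 is set under thermodynamic control, because the oxa-Michael addition to the electron-rich aryl enone is reversible and should settle in the chair with the aryl group and the C6 side chain both equatorial (2,6-cis, 2R). The step needs chelate over Felkin–Anh facial selectivity, secured by the benzyl ether at C1′ and a bidentate Lewis acid in a non-coordinating solvent, and ring closure over dehydration of the aldol, secured by the mild acid and by the stabilised benzylic cation character at C2; C6 and C1′ should not epimerise because ring opening takes place only at the benzylic O1–C2 bond.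

Step 8
Reactants: 12 (2R,6S)-2-[4-(benzyloxy)-3-methoxyphenyl]-6-{(1S)-1-(benzyloxy)-2-[4-(benzyloxy)phenyl]ethyl}oxan-4-one
Product: 13 (2R,4S,6S)-2-[4-(benzyloxy)-3-methoxyphenyl]-6-{(1S)-1-(benzyloxy)-2-[4-(benzyloxy)phenyl]ethyl}oxan-4-ol
Conditions: LiBH(s-Bu)3, THF, −78 °C; then H2O
Reagents that add atoms: none
Why: Substrate-controlled ketone reduction; the bulky hydride should attack the chair oxan-4-one (both substituents equatorial) from the equatorial direction and give the axial (4S) alcohol trans to the C2 and C6 substituents.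

Step 9
Reactants: 13 (2R,4S,6S)-2-[4-(benzyloxy)-3-methoxyphenyl]-6-{(1S)-1-(benzyloxy)-2-[4-(benzyloxy)phenyl]ethyl}oxan-4-ol
Product: 14 rhoiptelol B
Conditions: H2 (1 atm), 10% Pd/C, EtOAc, rt
Reagents that add atoms: none
Why: Hydrogenolysis should cleave the two aryl benzyl ethers and the alkyl benzyl ether; in a neutral, non-protic solvent and with the reaction stopped at complete debenzylation, the slower hydrogenolysis of the cyclic benzylic O1–C2 bond should not compete, and no stereocenter is affected.

**Compound list**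

1 | L-tyrosine, (S)-2-amino-3-(4-hydroxyphenyl)propanoic acid | N[C@@H](Cc1ccc(O)cc1)C(=O)O | starting material
2 | (S)-1-carboxylato-2-(4-hydroxyphenyl)ethane-1-diazonium (diazonium carboxylate) | N#[N+][C@@H](Cc1ccc(O)cc1)C(=O)[O-] | intermediate
3 | (R)-3-(4-hydroxybenzyl)oxiran-2-one (α-lactone) | O1[C@H](Cc2ccc(O)cc2)C1=O | intermediate
4 | (S)-2-hydroxy-3-(4-hydroxyphenyl)propanoic acid | O[C@@H](Cc1ccc(O)cc1)C(=O)O | intermediate
5 | benzyl (S)-3-[4-(benzyloxy)phenyl]-2-hydroxypropanoate | O[C@@H](Cc1ccc(OCc2ccccc2)cc1)C(=O)OCc1ccccc1 | intermediate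
6 | benzyl (S)-2-(benzyloxy)-3-[4-(benzyloxy)phenyl]propanoate | C(c1ccccc1)O[C@@H](Cc1ccc(OCc2ccccc2)cc1)C(=O)OCc1ccccc1 | intermediate
7 | (S)-2-(benzyloxy)-3-[4-(benzyloxy)phenyl]propanal | C(c1ccccc1)O[C@@H](Cc1ccc(OCc2ccccc2)cc1)C=O | intermediate
8 | dehydrozingerone, (E)-4-(4-hydroxy-3-methoxyphenyl)but-3-en-2-one | COc1cc(/C=C/C(C)=O)ccc1O | starting material
9 | (E)-4-[4-(benzyloxy)-3-methoxyphenyl]but-3-en-2-one | COc1cc(/C=C/C(C)=O)ccc1OCc1ccccc1 | intermediate
10 | (E)-{[4-(4-(benzyloxy)-3-methoxyphenyl)buta-1,3-dien-2-yl]oxy}triethylsilane | COc1cc(/C=C/C(=C)O[Si](CC)(CC)CC)ccc1OCc1ccccc1 | intermediate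
11 | (1E,5S,6S)-6-(benzyloxy)-1-[4-(benzyloxy)-3-methoxyphenyl]-7-[4-(benzyloxy)phenyl]-5-hydroxyhept-1-en-3-one | COc1cc(/C=C/C(=O)C[C@@H]([C@@H](OCc2ccccc2)Cc2ccc(OCc3ccccc3)cc2)O)ccc1OCc1ccccc1 | intermediate
12 | (2R,6S)-2-[4-(benzyloxy)-3-methoxyphenyl]-6-{(1S)-1-(benzyloxy)-2-[4-(benzyloxy)phenyl]ethyl}oxan-4-one | COc1cc([C@H]2CC(=O)C[C@@H]([C@@H](OCc3ccccc3)Cc3ccc(OCc4ccccc4)cc3)O2)ccc1OCc1ccccc1 | intermediate
13 | (2R,4S,6S)-2-[4-(benzyloxy)-3-methoxyphenyl]-6-{(1S)-1-(benzyloxy)-2-[4-(benzyloxy)phenyl]ethyl}oxan-4-ol | COc1cc([C@H]2C[C@H](O)C[C@@H]([C@@H](OCc3ccccc3)Cc3ccc(OCc4ccccc4)cc3)O2)ccc1OCc1ccccc1 | intermediate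
14 | rhoiptelol B, (2R,4S,6S)-2-(4-hydroxy-3-methoxyphenyl)-6-[(1S)-1-hydroxy-2-(4-hydroxyphenyl)ethyl]oxan-4-ol | COc1cc([C@H]2C[C@H](O)C[C@@H]([C@@H](O)Cc3ccc(O)cc3)O2)ccc1O | target

**Step count and risks**

Total step count: 9. Longest linear sequence: 7 steps (steps 1–4, then 7–9).

Steps most likely to fail:

1. Step 7. The aldol addition may proceed partly through the non-chelated (Felkin–Anh) mode and erode facial selectivity at C6, or the aldol adduct may dehydrate to the cross-conjugated dienone faster than the ring closes. The fallback sets out from 7 and comes back at 12, and closes the ring by C–C instead of C–O bond formation. Chelation-controlled Keck allylation of 7 (Bu3SnCH2CH=CH2, MgBr2·OEt2, CH2Cl2, −20 °C) should give (2S,3S)-2-(benzyloxy)-1-[4-(benzyloxy)phenyl]hex-5-en-3-ol F1. Prins cyclisation of F1 with commercial 4-(benzyloxy)-3-methoxybenzaldehyde (CF3CO2H, CH2Cl2, 0 °C to rt) should close the oxane at C2–C3 through a chair oxocarbenium ion with all substituents equatorial and give (2R,4R,6S)-2-[4-(benzyloxy)-3-methoxyphenyl]-6-{(1S)-1-(benzyloxy)-2-[4-(benzyloxy)phenyl]ethyl}oxan-4-yl 2,2,2-trifluoroacetate F2. Methanolysis (K2CO3, MeOH) should give the all-cis alcohol (2R,4R,6S)-2-[4-(benzyloxy)-3-methoxyphenyl]-6-{(1S)-1-(benzyloxy)-2-[4-(benzyloxy)phenyl]ethyl}oxan-4-ol F3, and Dess–Martin oxidation of F3 (NaHCO3, CH2Cl2) returns ketone 12.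

2. Step 9. Hydrogenolytic cleavage of the cyclic benzylic O1–C2 bond (ring opening) may compete with the slow removal of the secondary benzyl ether once the para-phenol is free. The fallback sets out from 13 and comes back at 14, and replaces reduction on a metal surface by Lewis-acid heterolysis: BCl3 with pentamethylbenzene as a non-basic benzyl-cation scavenger (CH2Cl2, −78 °C, then MeOH) should remove all three benzyl groups. This fallback makes no new compound (F0).

3. Step 4. Over-reduction to the primary alcohol, and epimerisation of the α-benzyloxy aldehyde during work-up or storage, may lower the yield and the enantiomeric purity. The fallback sets out from 6 and comes back at 7, and replaces partial reduction by full reduction and re-oxidation. LiAlH4 (THF, 0 °C) should reduce 6 to the configurationally stable (S)-2-(benzyloxy)-3-[4-(benzyloxy)phenyl]propan-1-ol F4, which can be purified and stored. F4 is oxidised just before use with Dess–Martin periodinane (NaHCO3, CH2Cl2, 0 °C) to 7, which is taken crude into step 7.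

Further compounds

F1 | step 7 | (2S,3S)-2-(benzyloxy)-1-[4-(benzyloxy)phenyl]hex-5-en-3-ol | C=CC[C@@H]([C@@H](OCc1ccccc1)Cc1ccc(OCc2ccccc2)cc1)O
F2 | step 7 | (2R,4R,6S)-2-[4-(benzyloxy)-3-methoxyphenyl]-6-{(1S)-1-(benzyloxy)-2-[4-(benzyloxy)phenyl]ethyl}oxan-4-yl 2,2,2-trifluoroacetate | COc1cc([C@H]2C[C@@H](OC(=O)C(F)(F)F)C[C@@H]([C@@H](OCc3ccccc3)Cc3ccc(OCc4ccccc4)cc3)O2)ccc1OCc1ccccc1
F3 | step 7 | (2R,4R,6S)-2-[4-(benzyloxy)-3-methoxyphenyl]-6-{(1S)-1-(benzyloxy)-2-[4-(benzyloxy)phenyl]ethyl}oxan-4-ol | COc1cc([C@H]2C[C@@H](O)C[C@@H]([C@@H](OCc3ccccc3)Cc3ccc(OCc4ccccc4)cc3)O2)ccc1OCc1ccccc1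
F0 | step 9 | none | none
F4 | step 4 | (S)-2-(benzyloxy)-3-[4-(benzyloxy)phenyl]propan-1-ol | OC[C@@H](OCc1ccccc1)Cc1ccc(OCc2ccccc2)cc1
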